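**Retrosynthetic overview**
- Bryostatin 16 ⇐ desilylation ⇐ Au(I) 6-endo-dig closure of ring C (O23→C19) ⇐ Pd alkyne–alkyne macrocyclisation (C20–C21) ⇐ Yamaguchi ester (C1–O25) of a C1–C20 acid and a C21–C27 ynoate alcohol.
- C1–C20 acid ⇐ Ru ene–yne coupling/oxa-Michael (ring B) of a C1–C12 allyl ketone with a C13–C19 TMS-alkyne diol; vinylsilane → bromide → enoate fixes the C13 geometry; ring A by C5-OH → C9 ketalisation.
- Key step: a [2,3]-Wittig–Still rearrangement makes the C18–C19 bond, the C18 quaternary centre and the (E)-C16=C17 alkene; C15 comes from (R)-glyceraldehyde acetonide.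
- C1–C12 from the atorvastatin keto ester (C5) by two OH-directed anti reductions (C7, C3); C21–C27 from methyl (R)-lactate (C26) and (R)-epichlorohydrin (C23), C25 by directed reduction.
- Ring order: temporary C1/C5 δ-lactone → B → A → macrocycle → C.

Assumption: compounds 1, 11, 25 and 29 are bought as single enantiomers; positions are given in bryostatin numbering. The endgame (steps 16–22, 31, 33–35) is modelled on the known bryostatin 16 ene–yne/diyne approach; nothing here has been run.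

**C1–C12 fragment**

Step 1
Reactants: 1, tert-butyl (5R)-6-cyano-5-hydroxy-3-oxohexanoate
Product: 2, tert-butyl (5R)-6-cyano-5-hydroxy-2,2-dimethyl-3-oxohexanoate
Conditions: MeI (4 eq), K2CO3, acetone, 40 °C
Reagents that add atoms: iodomethane, CI (twice)
Why: Double C-alkylation of the β-keto ester installs the C8 gem-dimethyl group; only the doubly activated CH2 is deprotonated by carbonate, so C5 is untouched.

Step 2
Reactants: 2
Product: 3, tert-butyl (3S,5R)-6-cyano-3,5-dihydroxy-2,2-dimethylhexanoate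
Conditions: Me4NBH(OAc)3, MeCN/AcOH, −30 → −20 °C
Reagents that add atoms: none
Why: Evans–Saksena reduction delivers hydride intramolecularly from the C5 alkoxyborohydride through a chair transition state, setting C7 1,3-anti to C5.

Step 3
Reactants: 3
Product: 4, 1-tert-butyl 9-methyl (3S,5S)-3,5-dihydroxy-2,2-dimethyl-7-oxononanedioate
Conditions: TMSCl, imidazole, THF (in situ O-silylation); activated Zn, BrCH2CO2Me (slow addition), THF, reflux; then 1 M HCl, 0 °C
Reagents that add atoms: methyl bromoacetate, BrCC(=O)OC; water, O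
Why: Blaise reaction of the Reformatsky reagent with the nitrile (as on O-silylated β-hydroxy nitriles in statin manufacture) gives the C1–C3 β-keto ester after hydrolysis; the hindered tert-butyl ester is inert.

Step 4
Reactants: 4
Product: 5, 1-tert-butyl 9-methyl (3S,5R,7R)-3,5,7-trihydroxy-2,2-dimethylnonanedioate
Conditions: Me4NBH(OAc)3, MeCN/AcOH, −30 °C
Reagents that add atoms: none
Why: A second Evans–Saksena reduction, again directed by the C5 hydroxyl (the only OH β to the ketone), sets C3 1,3-anti to C5.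

Step 5
Reactants: 5
Product: 6, tert-butyl (3S)-3-hydroxy-4-[(2R,4R)-4-hydroxy-6-oxooxan-2-yl]-2,2-dimethylbutanoate
Conditions: PPTS (cat.), toluene, 60 °C
Reagents that add atoms: none
Why: Acid-catalysed lactonisation of the δ-hydroxy methyl ester ties up C5-OH and C1 as a δ-lactone; the tert-butyl ester does not transesterify.

Step 6
Reactants: 6
Product: 7, tert-butyl (3S)-4-[(2S,4R)-4-(TBSO)-6-oxooxan-2-yl]-3-hydroxy-2,2-dimethylbutanoate
Conditions: TBSCl (1.1 eq), imidazole, DMF, 0 °C → rt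
Reagents that add atoms: TBSCl, CC(C)(C)[Si](C)(C)Cl
Why: Silylation selects the lactone (C3) hydroxyl over the neopentyl C7 carbinol next to the quaternary carbon, the same steric bias used on statin lactones.

Step 7
Reactants: 7
Product: 8, tert-butyl (3S)-4-[(2S,4R)-4-(TBSO)-6-oxooxan-2-yl]-2,2-dimethyl-3-(pivaloyloxy)butanoate
Conditions: PivCl, DMAP, pyridine, 40 °C
Reagents that add atoms: pivaloyl chloride, CC(C)(C)C(=O)Cl
Why: DMAP-catalysed acylation of the one remaining hydroxyl installs the final C7 pivalate early.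

Step 8
Reactants: 8
Product: 9, (3S)-4-[(2S,4R)-4-(TBSO)-6-oxooxan-2-yl]-2,2-dimethyl-3-(pivaloyloxy)butanoic acid
Conditions: TMSOTf, 2,6-lutidine, CH2Cl2, 0 °C; aqueous work-up
Reagents that add atoms: none
Why: Silyl triflate cleaves the tert-butyl ester by loss of isobutene without touching the TBS ether, pivalate or lactone.

Step 9
Reactants: 9
Product: 10, (2S)-1-[(2S,4R)-4-(TBSO)-6-oxooxan-2-yl]-3,3-dimethyl-4-oxohept-6-en-2-yl pivalate
Conditions: 1-chloro-N,N,2-trimethylpropenylamine (Ghosez), CH2Cl2, 0 °C → rt; then allylSnBu3, BnPdCl(PPh3)2 (3 mol %), THF, 50 °C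
Reagents that add atoms: allyltributylstannane, C=CC[Sn](CCCC)(CCCC)CCCC
Why: Stille acylation of the non-enolisable acid chloride gives the β,γ-unsaturated C9 ketone chemoselectively in the presence of the lactone and pivalate.

**C13–C19 fragment (key step)**

Step 10
Reactants: 11, (R)-2,2-dimethyl-1,3-dioxolane-4-carbaldehyde
Product: 12, (1RS)-1-[(4R)-2,2-dimethyl-1,3-dioxolan-4-yl]-3-methylbut-2-en-1-ol
Conditions: 2-methyl-1-propenylMgBr, THF, −78 → 0 °C
Reagents that add atoms: 2-methyl-1-propenylmagnesium bromide, CC(C)=C[Mg]Br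
Why: Grignard addition gives the C16 allylic alcohol; its configuration is irrelevant because C16 becomes sp2 in step 15, while C15 is the pool stereocentre.

Step 11
Reactants: 12
Product: 13, tributyl({(1RS)-1-[(4R)-2,2-dimethyl-1,3-dioxolan-4-yl]-3-methylbut-2-en-1-yl}oxymethyl)stannane
Conditions: KH, Bu3SnCH2I, THF, 0 °C → rt
Reagents that add atoms: (iodomethyl)tributylstannane, CCCC[Sn](CCCC)(CCCC)CI
Why: Williamson etherification (Still's stannylmethylation) installs the carbanion precursor on the C16 oxygen.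

Step 12
Reactants: 13
Product: 14, (2R,3RS)-5-methyl-3-[(tributylstannyl)methoxy]hex-4-ene-1,2-diol
Conditions: CSA (cat.), MeOH, 0 °C → rt
Reagents that add atoms: none
Why: Mild transacetalisation removes the terminal acetonide without ionising the allylic ether or cleaving the C–Sn bond.

Step 13
Reactants: 14
Product: 15, (2R)-2-{(1RS)-3-methyl-1-[(tributylstannyl)methoxy]but-2-en-1-yl}oxirane
Conditions: NaH, N-tosylimidazole, THF, 0 °C → rt
Reagents that add atoms: none
Why: One-pot primary sulfonylation and intramolecular Williamson closure gives the terminal epoxide with C15 retained (its C–O bond is not broken).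

Step 14
Reactants: 15
Product: 16, (4R,5RS)-7-methyl-5-[(tributylstannyl)methoxy]-1-(trimethylsilyl)oct-6-en-1-yn-4-ol
Conditions: TMSC≡CH, n-BuLi, THF, −78 °C; BF3·OEt2; then 15, −78 °C
Reagents that add atoms: (trimethylsilyl)acetylene, C#C[Si](C)(C)C
Why: Yamaguchi–Hirao alkynylation opens the epoxide at the terminal carbon (C14); it is done before the alkene is moved next to C15, so no vinyl-epoxide regiochemistry problem arises.

Step 15
Reactants: 16
Product: 17, (3E,5R)-2,2-dimethyl-8-(trimethylsilyl)oct-3-en-7-yne-1,5-diol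
Conditions: n-BuLi (2.2 eq), THF, −78 °C
Reagents that add atoms: none
Why: Sn–Li exchange triggers the [2,3]-Wittig–Still sigmatropic rearrangement, forming C18–C19 and the quaternary C18; the cis-methyl forces the C15 substituent pseudo-equatorial, so both C16 epimers give the (E)-C16=C17 alkene.

**Fragment union and northern acid**

Step 16
Reactants: 10; 17
Product: 18, C1–C19 ketone: 2,6-cis-oxane B ring (11S,15R) with (Z)-C13=CH–SiMe3, C9 ketone, C7 OPiv, C1/C5 δ-lactone with C3 OTBS, (E)-C16=C17, C19 CH2OH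
Conditions: CpRu(MeCN)3PF6 (10 mol %), CH2Cl2, rt
Reagents that add atoms: none
Why: Trost Ru-catalysed alkene–alkyne coupling joins C12 to C13 with cis delivery of H (silicon ends up trans to C12); the resulting enone is trapped by C15-OH in a chair oxa-Michael addition, setting C11 cis to C15.

Step 17
Reactants: 18
Product: 19, as 18 with (Z)-C13=CHBr
Conditions: NBS, DMF, 0 °C
Reagents that add atoms: N-bromosuccinimide, O=C1CCC(=O)N1Br
Why: ipso-Bromodesilylation of the vinylsilane in a polar solvent proceeds with retention of alkene geometry.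

Step 18
Reactants: 19
Product: 20, vinyl bromide with ring A closed as the (9S) methyl ketal, C1 methyl ester, C3 OTBS, C7 OPiv, C19 CH2OH
Conditions: K2CO3, MeOH, 0 °C; then PPTS, HC(OMe)3, MeOH, rt
Reagents that add atoms: methanol, CO (ester and ketal methoxy groups)
Why: Lactone methanolysis frees C5-OH, which closes onto the C9 ketone; acid-catalysed ketalisation gives the thermodynamic axial methoxy ketal, protecting C5 from re-lactonising later.

Step 19
Reactants: 20
Product: 21, as 20 with (Z)-C13=CH–CO2Me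
Conditions: Pd(OAc)2, dppf, CO (1 atm), Et3N, MeOH/DMF, 70 °C
Reagents that add atoms: carbon monoxide, [C-]#[O+]; methanol, CO
Why: Pd-catalysed methoxycarbonylation of the vinyl bromide retains geometry, giving the exocyclic enoate with the ester cis to C14.

Step 20
Reactants: 21
Product: 22, C19 aldehyde
Conditions: Dess–Martin periodinane, NaHCO3, CH2Cl2, rt
Reagents that add atoms: none
Why: Dess–Martin oxidation of the only free hydroxyl gives a non-enolisable neopentyl aldehyde.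

Step 21
Reactants: 22
Product: 23, C19≡C20 terminal alkyne (C1 methyl ester)
Conditions: dimethyl (1-diazo-2-oxopropyl)phosphonate, K2CO3, MeOH, 0 °C → rt
Reagents that add atoms: Ohira–Bestmann reagent, CC(=O)C(=[N+]=[N-])P(=O)(OC)OC
Why: Ohira–Bestmann (Seyferth–Gilbert) homologation adds C20; it is placed after the TMS-alkyne and the vinyl bromide are gone, so neither interferes.

Step 22
Reactants: 23
Product: 24, C1 carboxylic acid
Conditions: Me3SnOH, 1,2-dichloroethane, 80 °C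
Reagents that add atoms: trimethyltin hydroxide, C[Sn](C)(C)O
Why: Trimethyltin hydroxide hydrolyses the unhindered saturated C1 methyl ester in preference to the conjugated enoate and the pivalate.

**C21–C27 fragment**

Step 23
Reactants: 25, methyl (R)-lactate
Product: 26, methyl (2R)-2-(TBSO)propanoate
Conditions: TBSCl, imidazole, DMF, rt
Reagents that add atoms: TBSCl, CC(C)(C)[Si](C)(C)Cl
Why: Silylation fixes the final C26 protecting group.

Step 24
Reactants: 26
Product: 27, (2R)-2-(TBSO)propanal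
Conditions: DIBAL-H, CH2Cl2, −78 °C
Reagents that add atoms: none
Why: Partial reduction at −78 °C stops at the aldehyde without epimerising C26.

Step 25
Reactants: 27
Product: 28, 2-[(1R)-1-(TBSO)ethyl]-1,3-dithiane
Conditions: HS(CH2)3SH, MgBr2·OEt2, Et2O, rt
Reagents that add atoms: propane-1,3-dithiol, SCCCS
Why: Mild Lewis-acid dithioacetalisation makes C25 an acyl-anion equivalent (Corey–Seebach umpolung) while keeping the TBS ether.

Step 26
Reactants: 28; 29, (R)-epichlorohydrin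
Product: 30, 2-[(1R)-1-(TBSO)ethyl]-2-{[(2R)-oxiran-2-yl]methyl}-1,3-dithiane
Conditions: t-BuLi, THF/HMPA, −78 °C (10 min); then 29, −78 → −25 °C
Reagents that add atoms: none
Why: The lithiated dithiane opens the epoxide CH2 of epichlorohydrin and the alkoxide recloses onto the chloride, forming C24–C25 and transferring the pool stereocentre as C23.

Step 27
Reactants: 30
Product: 31, methyl (5S)-6-{2-[(1R)-1-(TBSO)ethyl]-1,3-dithian-2-yl}-5-hydroxyhex-2-ynoate
Conditions: methyl propiolate, n-BuLi, THF, −78 °C; BF3·OEt2; then 30, −78 °C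
Reagents that add atoms: methyl propiolate, C#CC(=O)OC
Why: Yamaguchi–Hirao opening at the terminal carbon forms C21–C22, the C23 hydroxyl and the ynoate in one step.

Step 28
Reactants: 31
Product: 32, methyl (5S,8R)-8-(TBSO)-5-hydroxy-7-oxonon-2-ynoate
Conditions: PhI(O2CCF3)2, NaHCO3, MeCN/H2O, 0 °C
Reagents that add atoms: water, O
Why: Buffered oxidative dethioacetalisation unmasks the C25 ketone without touching the ynoate or epimerising C26.

Step 29
Reactants: 32
Product: 33, methyl (5S,7R,8R)-8-(TBSO)-5,7-dihydroxynon-2-ynoate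
Conditions: Me4NBH(OAc)3, MeCN/AcOH, −30 °C
Reagents that add atoms: none
Why: Evans–Saksena reduction directed by C23-OH sets C25 1,3-anti; this is also the Felkin face relative to the C26 silyloxy group (1,2-syn), so the two controls reinforce.

Step 30
Reactants: 33
Product: 34, methyl (5S,7R,8R)-8-(TBSO)-7-hydroxy-5-(triethylsilyloxy)non-2-ynoate
Conditions: TESCl (1.05 eq), imidazole, CH2Cl2, −40 °C
Reagents that add atoms: chlorotriethylsilane, CC[Si](CC)(CC)Cl
Why: Silylation selects the C23 hydroxyl (flanked by two CH2) over C25-OH, which is shielded by the adjacent CH(OTBS)CH3.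

**Endgame**

Step 31
Reactants: 24; 34
Product: 35, C25 ester of 24 with 34
Conditions: 2,4,6-trichlorobenzoyl chloride, Et3N, toluene, rt; then 34, DMAP
Reagents that add atoms: none
Why: Yamaguchi esterification acylates the only free hydroxyl (C25) with retention; the C9 ketal prevents δ-lactonisation of the activated acid.

Step 32
Reactants: 35
Product: 36, seco-diyne with free C23-OH and C9 hemiketal (C3 and C26 still OTBS)
Conditions: PPTS, MeCN/H2O (10:1), 40 °C
Reagents that add atoms: water, O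
Why: Mild aqueous acid cleaves the TES ether and hydrolyses the C9 methyl ketal to the thermodynamic (9S) hemiketal before the acid-labile C ring exists; the secondary TBS ethers survive.

Step 33
Reactants: 36
Product: 37, 26-membered macrolactone enyne: C19≡C20–C21(=CH–CO2Me, E), C23-OH
Conditions: Pd(OAc)2 (12 mol %), tris(2,6-dimethoxyphenyl)phosphine (15 mol %), toluene (0.002 M), rt
Reagents that add atoms: none
Why: Trost Pd-catalysed alkyne–alkyne coupling adds the C20–H syn across the ynoate, forming C20–C21 and placing the ester cis to C22 (21E).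

Step 34
Reactants: 37
Product: 38, 3,26-bis-O-TBS bryostatin 16
Conditions: AuCl(PPh3)/AgSbF6 (20 mol %), NaHCO3, CH2Cl2/MeCN, 0 °C → rt
Reagents that add atoms: none
Why: Au(I) activation of the alkyne directs a 6-endo-dig hydroalkoxylation by C23-OH at C19, closing ring C as the dienol ether under buffered, non-acidic conditions.

Step 35
Reactants: 38
Product: 39, bryostatin 16
Conditions: TBAF, THF, rt
Reagents that add atoms: none
Why: Fluoride removes both TBS ethers without acid, so the dienol ether, the pivalate and the enoates are preserved.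

**Compound list**

1 | tert-butyl (5R)-6-cyano-5-hydroxy-3-oxohexanoate | O[C@H](CC#N)CC(=O)CC(=O)OC(C)(C)C | starting material
2 | tert-butyl (5R)-6-cyano-5-hydroxy-2,2-dimethyl-3-oxohexanoate | O[C@H](CC#N)CC(=O)C(C)(C)C(=O)OC(C)(C)C | intermediate
3 | tert-butyl (3S,5R)-6-cyano-3,5-dihydroxy-2,2-dimethylhexanoate | O[C@H](CC#N)C[C@H](O)C(C)(C)C(=O)OC(C)(C)C | intermediate
4 | 1-tert-butyl 9-methyl (3S,5S)-3,5-dihydroxy-2,2-dimethyl-7-oxononanedioate | O[C@H](CC(=O)CC(=O)OC)C[C@H](O)C(C)(C)C(=O)OC(C)(C)C | intermediate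
5 | 1-tert-butyl 9-methyl (3S,5R,7R)-3,5,7-trihydroxy-2,2-dimethylnonanedioate | O[C@H](C[C@@H](O)CC(=O)OC)C[C@H](O)C(C)(C)C(=O)OC(C)(C)C | intermediate
6 | tert-butyl (3S)-3-hydroxy-4-[(2R,4R)-4-hydroxy-6-oxooxan-2-yl]-2,2-dimethylbutanoate | O1[C@H](C[C@@H](O)CC1=O)C[C@H](O)C(C)(C)C(=O)OC(C)(C)C | intermediate
7 | tert-butyl (3S)-4-[(2S,4R)-4-(TBSO)-6-oxooxan-2-yl]-3-hydroxy-2,2-dimethylbutanoate | O1[C@H](C[C@@H](O[Si](C)(C)C(C)(C)C)CC1=O)C[C@H](O)C(C)(C)C(=O)OC(C)(C)C | intermediate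
8 | tert-butyl (3S)-4-[(2S,4R)-4-(TBSO)-6-oxooxan-2-yl]-2,2-dimethyl-3-(pivaloyloxy)butanoate | O1[C@H](C[C@@H](O[Si](C)(C)C(C)(C)C)CC1=O)C[C@H](OC(=O)C(C)(C)C)C(C)(C)C(=O)OC(C)(C)C | intermediate
9 | (3S)-4-[(2S,4R)-4-(TBSO)-6-oxooxan-2-yl]-2,2-dimethyl-3-(pivaloyloxy)butanoic acid | O1[C@H](C[C@@H](O[Si](C)(C)C(C)(C)C)CC1=O)C[C@H](OC(=O)C(C)(C)C)C(C)(C)C(=O)O | intermediate
10 | (2S)-1-[(2S,4R)-4-(TBSO)-6-oxooxan-2-yl]-3,3-dimethyl-4-oxohept-6-en-2-yl pivalate | O1[C@H](C[C@@H](O[Si](C)(C)C(C)(C)C)CC1=O)C[C@H](OC(=O)C(C)(C)C)C(C)(C)C(=O)CC=C | intermediate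
11 | (R)-2,2-dimethyl-1,3-dioxolane-4-carbaldehyde | O=C[C@H]1COC(C)(C)O1 | starting material
12 | (1RS)-1-[(4R)-2,2-dimethyl-1,3-dioxolan-4-yl]-3-methylbut-2-en-1-ol | CC(C)=CC(O)[C@H]1COC(C)(C)O1 | intermediate
13 | tributyl({(1RS)-1-[(4R)-2,2-dimethyl-1,3-dioxolan-4-yl]-3-methylbut-2-en-1-yl}oxymethyl)stannane | CC(C)=CC(OC[Sn](CCCC)(CCCC)CCCC)[C@H]1COC(C)(C)O1 | intermediate
14 | (2R,3RS)-5-methyl-3-[(tributylstannyl)methoxy]hex-4-ene-1,2-diol | CC(C)=CC(OC[Sn](CCCC)(CCCC)CCCC)[C@H](O)CO | intermediate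
15 | (2R)-2-{(1RS)-3-methyl-1-[(tributylstannyl)methoxy]but-2-en-1-yl}oxirane | CC(C)=CC(OC[Sn](CCCC)(CCCC)CCCC)[C@H]1CO1 | intermediate
16 | (4R,5RS)-7-methyl-5-[(tributylstannyl)methoxy]-1-(trimethylsilyl)oct-6-en-1-yn-4-ol | C[Si](C)(C)C#CC[C@@H](O)C(OC[Sn](CCCC)(CCCC)CCCC)C=C(C)C | intermediate
17 | (3E,5R)-2,2-dimethyl-8-(trimethylsilyl)oct-3-en-7-yne-1,5-diol | C[Si](C)(C)C#CC[C@@H](O)/C=C/C(C)(C)CO | intermediate
18 | C1–C19 ketone: cis-oxane B ring (11S,15R), (Z)-C13=CHSiMe3, C9 ketone, C7 OPiv, C1/C5 δ-lactone, C3 OTBS, C19 OH | C[Si](C)(C)/C=C1/C[C@@H](CC(=O)C(C)(C)[C@@H](OC(=O)C(C)(C)C)C[C@H]2C[C@@H](O[Si](C)(C)C(C)(C)C)CC(=O)O2)O[C@H](C1)/C=C/C(C)(C)CO | intermediate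
19 | as 18 with (Z)-C13=CHBr | Br/C=C1/C[C@@H](CC(=O)C(C)(C)[C@@H](OC(=O)C(C)(C)C)C[C@H]2C[C@@H](O[Si](C)(C)C(C)(C)C)CC(=O)O2)O[C@H](C1)/C=C/C(C)(C)CO | intermediate
20 | A/B bicycle: (9S) methyl ketal, C1 methyl ester, C3 OTBS, C7 OPiv, vinyl bromide, C19 OH | Br/C=C1/C[C@@H](C[C@]2(OC)O[C@H](C[C@@H](O[Si](C)(C)C(C)(C)C)CC(=O)OC)C[C@H](OC(=O)C(C)(C)C)C2(C)C)O[C@H](C1)/C=C/C(C)(C)CO | intermediate
21 | as 20 with (Z)-C13=CH–CO2Me | COC(=O)/C=C1/C[C@@H](C[C@]2(OC)O[C@H](C[C@@H](O[Si](C)(C)C(C)(C)C)CC(=O)OC)C[C@H](OC(=O)C(C)(C)C)C2(C)C)O[C@H](C1)/C=C/C(C)(C)CO | intermediate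
22 | C19 aldehyde | COC(=O)/C=C1/C[C@@H](C[C@]2(OC)O[C@H](C[C@@H](O[Si](C)(C)C(C)(C)C)CC(=O)OC)C[C@H](OC(=O)C(C)(C)C)C2(C)C)O[C@H](C1)/C=C/C(C)(C)C=O | intermediate
23 | C19≡C20 alkyne, C1 methyl ester | COC(=O)/C=C1/C[C@@H](C[C@]2(OC)O[C@H](C[C@@H](O[Si](C)(C)C(C)(C)C)CC(=O)OC)C[C@H](OC(=O)C(C)(C)C)C2(C)C)O[C@H](C1)/C=C/C(C)(C)C#C | intermediate
24 | C1–C20 acid | COC(=O)/C=C1/C[C@@H](C[C@]2(OC)O[C@H](C[C@@H](O[Si](C)(C)C(C)(C)C)CC(=O)O)C[C@H](OC(=O)C(C)(C)C)C2(C)C)O[C@H](C1)/C=C/C(C)(C)C#C | intermediate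
25 | methyl (R)-lactate | C[C@@H](O)C(=O)OC | starting material
26 | methyl (2R)-2-(TBSO)propanoate | C[C@@H](O[Si](C)(C)C(C)(C)C)C(=O)OC | intermediate
27 | (2R)-2-(TBSO)propanal | C[C@@H](O[Si](C)(C)C(C)(C)C)C=O | intermediate
28 | 2-[(1R)-1-(TBSO)ethyl]-1,3-dithiane | C[C@@H](O[Si](C)(C)C(C)(C)C)C1SCCCS1 | intermediate
29 | (R)-epichlorohydrin | ClC[C@H]1CO1 | starting material
30 | 2-[(1R)-1-(TBSO)ethyl]-2-{[(2R)-oxiran-2-yl]methyl}-1,3-dithiane | C[C@@H](O[Si](C)(C)C(C)(C)C)C1(C[C@@H]2CO2)SCCCS1 | intermediate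
31 | methyl (5S)-6-{2-[(1R)-1-(TBSO)ethyl]-1,3-dithian-2-yl}-5-hydroxyhex-2-ynoate | COC(=O)C#CC[C@H](O)CC1(SCCCS1)[C@@H](C)O[Si](C)(C)C(C)(C)C | intermediate
32 | methyl (5S,8R)-8-(TBSO)-5-hydroxy-7-oxonon-2-ynoate | COC(=O)C#CC[C@H](O)CC(=O)[C@@H](C)O[Si](C)(C)C(C)(C)C | intermediate
33 | methyl (5S,7R,8R)-8-(TBSO)-5,7-dihydroxynon-2-ynoate | COC(=O)C#CC[C@H](O)C[C@@H](O)[C@@H](C)O[Si](C)(C)C(C)(C)C | intermediate
34 | methyl (5S,7R,8R)-8-(TBSO)-7-hydroxy-5-(triethylsilyloxy)non-2-ynoate | COC(=O)C#CC[C@H](O[Si](CC)(CC)CC)C[C@@H](O)[C@@H](C)O[Si](C)(C)C(C)(C)C | intermediate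
35 | C25 ester of 24 and 34 (C9 OMe, C23 OTES, C3/C26 OTBS) | COC(=O)/C=C1/C[C@@H](C[C@]2(OC)O[C@H](C[C@@H](O[Si](C)(C)C(C)(C)C)CC(=O)O[C@@H]([C@@H](C)O[Si](C)(C)C(C)(C)C)C[C@H](CC#CC(=O)OC)O[Si](CC)(CC)CC)C[C@H](OC(=O)C(C)(C)C)C2(C)C)O[C@H](C1)/C=C/C(C)(C)C#C | intermediate
36 | seco-diyne, C23 OH, C9 hemiketal | COC(=O)/C=C1/C[C@@H](C[C@]2(O)O[C@H](C[C@@H](O[Si](C)(C)C(C)(C)C)CC(=O)O[C@@H]([C@@H](C)O[Si](C)(C)C(C)(C)C)C[C@H](CC#CC(=O)OC)O)C[C@H](OC(=O)C(C)(C)C)C2(C)C)O[C@H](C1)/C=C/C(C)(C)C#C | intermediate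
37 | macrocyclic enyne (C20–C21 bond, 21E), C23 OH | COC(=O)/C=C1/C[C@H]2C[C@]3(O)O[C@H](C[C@@H](O[Si](C)(C)C(C)(C)C)CC(=O)O[C@@H]([C@@H](C)O[Si](C)(C)C(C)(C)C)C[C@@H](O)C/C(=C\C(=O)OC)C#CC(C)(C)/C=C/[C@@H](C1)O2)C[C@H](OC(=O)C(C)(C)C)C3(C)C | intermediate
38 | 3,26-bis-O-TBS bryostatin 16 | COC(=O)/C=C1/C[C@H]2C[C@]3(O)O[C@H](C[C@@H](O[Si](C)(C)C(C)(C)C)CC(=O)O[C@@H]([C@@H](C)O[Si](C)(C)C(C)(C)C)C[C@@H]4C/C(=C\C(=O)OC)C=C(O4)C(C)(C)/C=C/[C@@H](C1)O2)C[C@H](OC(=O)C(C)(C)C)C3(C)C | intermediate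
39 | bryostatin 16 | COC(=O)/C=C1/C[C@H]2C[C@]3(O)O[C@H](C[C@@H](O)CC(=O)O[C@@H]([C@@H](C)O)C[C@@H]4C/C(=C\C(=O)OC)C=C(O4)C(C)(C)/C=C/[C@@H](C1)O2)C[C@H](OC(=O)C(C)(C)C)C3(C)C | target

**Totals**
- Total steps: 35.
- Longest linear sequence: 21 (steps 1–9, 16–22, 31–35).

**Three steps most likely to fail**
- Step 16 (Ru ene–yne coupling/oxa-Michael): conversion is likely to be low with the free diol and the lactone present. Fallback: build ring B by a Prins-type pyran annulation between a C9–C13 hydroxy allylsilane (from the C1–C9 acid chloride) and the C15 enal, then ozonolysis and olefination of the C13 ketone, with separation of the enoate isomers.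
- Step 26 (lithiated β-silyloxy dithiane with epichlorohydrin): β-elimination of the silyloxide can compete. Fallback: drop the acyl anion and set C23 by 1,3-anti chelation-controlled allenylstannane addition (MgBr2) to a β-PMB-oxy aldehyde. That aldehyde comes from the lactate Weinreb amide via allylMgBr, L-Selectride (Felkin, syn), PMB protection and ozonolysis; TES protection, carboxylation and DDQ then follow (two steps longer).
- Step 15 ([2,3]-Wittig–Still with the adjacent C15 alkoxide): [1,2]-shift or poor conversion of the dianion is possible. Fallback: form C16=C17 by Julia–Kocienski olefination of a C15-protected C16 aldehyde with a 2,2-dimethyl-3-(PMB-oxy)propyl PT-sulfone, carrying C19 as the PMB ether until the alkyne is installed.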